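Which vessel turns the most Z into G from one charge: the tank, the closed flask, or the flask that receives Z slowly?

common to all: X 3.3 mM

| run | Z | E | remark | time |
|---|---|---|---|---|
| autumn | 0.10 M | 2.6 mM | run made earlier |  |
| noon | 0.10 M | 3.6 mM | run made earlier |  |
| dawn | 0.10 M | 5.7 mM | run made earlier |  |
| Saturday's | 0.10 M | 2.6 mM | a single well-mixed tank run continuously and read at steady state, 6.0 d in it on average |  |
| Sunday's | 0.10 M | 2.6 mM | a closed flask charged with all of it at once and left for 6.0 d | 6.0 d |
| Wednesday's | 0.10 M (fed, over 6.00 d) | 2.6 mM | a stirred flask in which Z is dosed at a steady rate over 6.00 d without added volume, worked up at 6.0 d | 6.0 d |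

| run | time / d | G / % | Z / % |
|---|---|---|---|
| autumn | 0.500 | 4 | 96 |
| autumn | 0.833 | 7 | 96 |
| autumn | 1.67 | 8 | 89 |
| autumn | 3.00 | 18 | 83 |
| autumn | 6.00 | 30 | 69 |
| noon | 1.25 | 5 | 91 |
| noon | 3.00 | 10 | 88 |
| noon | 4.00 | 14 | 88 |
| noon | 6.00 | 20 | 81 |
| noon | 8.00 | 20 | 78 |
| dawn | 1.25 | 3 | 99 |
| dawn | 3.00 | 3 | 98 |
| dawn | 4.00 | 4 | 95 |
| dawn | 6.00 | 5 | 94 |
| dawn | 8.00 | 9 | 87 |

(readings scatter by 2 percentage points)

* the set-up with the highest amount of G at the outlet or at the end, in percent of the Z put in ("none" if the first two lie within 2 percentage points) (Saturday's / Sunday's / Wednesday's / none)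
* amount of G at the outlet or at the end, in percent of the Z put in, Saturday's
* amount of G at the outlet or at the end, in percent of the Z put in, Sunday's
* amount of G at the outlet or at the end, in percent of the Z put in, Wednesday's

- the stated concentrations are those of everything mixed, before any reaction; amounts are the same in each set-up
- what was read earlier has a scatter of 2 percentage points, one standard deviation
- the feed brings no volume worth counting
- the earlier runs were made in a closed, stirred flask

I follow one Z molecule. The autumn run has the charge of all three set-ups, and its Z and G readings sum to about the whole charge, so the molecule's fork is simple: it turns into G or stays Z. I assume a constant daily risk of turning, which makes the reaction pseudo-first-order in cZ. In the autumn run 69% of Z remains at 6.00 d, so the stay number D, the daily risk times the days spent in the vessel, is 0.371. That is a risk of 0.0618 d⁻¹, and the full stay in each set-up is 6.0 d, in the tank on average.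

In the closed flask the molecule survives with chance exp(−D), giving 31.0% G. In the tank, turning competes with washing out at odds of D to one, so the chance of G is D/(1+D), or 27.1%, less than the closed flask gives. In the fed flask the arrival time is spread evenly over the run, so I average survival over stays from zero to full. That gives 16.5%, the lowest of my three.

The weak link is D itself, which hangs on one reading and one assumed order. G, read separately, gives 0.357, so the value stands. For the order, constant risk predicts 83.1% Z at 3.00 d, and the reading is 83%. A straight line predicts 84.5%, also within the scatter, so the order stays open.

The forecast, from a stay number of 0.36, names Sunday's, with 26% (22% to 31%) for Saturday's, 30% (27% to 33%) for Sunday's and 16% (13% to 24%) for Wednesday's: “The batch flask comes out best, though its margin over the tank is modest.”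

The flask gives 27.9% for Saturday's, 32.1% for Sunday's and 17.1% for Wednesday's, so Sunday's is best.

    Z + X → X + G (k = 0.0670 M⁻¹ min⁻¹)
    2 X ⇌ J, settled at all times (K = 380 M⁻¹)
    X + E ⇌ L, settled at all times (K = 11000 M⁻¹)

Wednesday's stops at 17.1% through two things acting together: the time given, against 97.5% at 60.0 d, and the binding of X + E into L, without which that flask gives 33.6%. The slow dosing of Z is a further part, with 32.1% in Wednesday's without it. If the dose instead goes in over a tenth of the run, a molecule arrives on average halfway through that dose, which leaves it a stay number of 0.352 and a G of 29.7%. The flask dosed that way gives 30.8%.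

(The runs were generated by integration for an exercise; noise was put on by code.)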